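The alpha run takes 2.00 h to give 41.6 % of target, longer than the 1.33 h in which the gamma run gives 41.7 %, at the same starting concentration.

| setting | alpha | gamma | beta | flask |
|---|---|---|---|---|
| starting material | 0.20 M | 0.20 M | 0.30 M | 0.20 M |
| enzyme | 7.1 × 10⁻⁴ mol% | 0.0011 mol% | 5.1 × 10⁻⁴ mol% | 5.1 × 10⁻⁴ mol% |
| remark | run made earlier | run made earlier | run made earlier |  |

| run | time / h | target / % |
|---|---|---|
| alpha | 0.417 | 21.2 |
| alpha | 1.33 | 35.6 |
| alpha | 2.00 | 41.6 |
| alpha | 3.00 | 48.5 |
| alpha | 5.00 | 54.5 |
| gamma | 0.417 | 24.7 |
| gamma | 1.33 | 41.7 |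
| gamma | 2.00 | 48.3 |
| gamma | 3.00 | 55.4 |
| gamma | 5.00 | 64.3 |
| beta | 1.00 | 19.8 |
| beta | 2.00 | 27.1 |
| beta | 3.00 | 30.1 |
| beta | 4.00 | 33.3 |
| beta | 5.00 | 37.5 |

(readings scatter by 1 percentage point)

- factor on the rate of making target when 30 % of the starting material are converted if enzyme is charged twice over
- factor on the rate when 30 % of the starting material are converted if enzyme is charged at 0.005 mol% instead



I divide the logarithm of that time ratio by the logarithm of the enzyme ratio:

n = 0.932

This loading exponent n, the power of the enzyme charge that the rate at fixed conversion follows, is the apparent order in enzyme, and as a reading it carries the scatter. The pair near 48.5 % gives 0.926.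

The alpha run's rates form a ladder. Expressed as fractions of the charge, target forms at 0.508 h⁻¹ up to 0.417 h, at 0.158 h⁻¹ up to 1.33 h, and at 0.0300 h⁻¹ between 3.00 h and 5.00 h, so the first rung is quicker than the others. The gamma run descends these rungs sooner, so I compare loadings on one rung, 30 % conversion, and work in common logarithms:

doubled enzyme: log factor = 0.281, factor 1.91

enzyme at 0.005 mol%: log factor = 0.924, factor 8.39

The forecast gives 1.95 and 9, higher than my second factor, and says the curves “points to order about 0.9–1 in enzyme”.

The flask gives 1.92 and 9.09.

    starting material + enzyme → target + enzyme, rate k1*[starting material]*[enzyme]/(1 + ([starting material]/Km1) + ([starting material]/Ksi1)^2) (0.120 M, 0.150 M, k = 770 M⁻¹ s⁻¹)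
    starting material → uncatalysed product (k = 4.50 × 10⁻⁶ s⁻¹)
    2 enzyme → spent catalyst (k = 510 M⁻¹ s⁻¹)

Put back into the loading exponent, these results give 0.941 for the doubled flask and 0.967 for the flask at 0.005 mol%, beside the 0.932 read from the runs. At 30 % conversion, the flask at 5.1 × 10⁻⁴ mol% holds 80.8 % of its catalyst as spent catalyst and 19.2 % as enzyme, while the flask at 0.005 mol% holds 82.2 % and 17.8 %. The charge ratio 9.80 times the ratio of these enzyme shares gives 9.09, beside the forecast's 9. For the forecast to fail, a run at 0.005 mol% has to show an enzyme share at that conversion that puts this product outside the margin, and a share merely below that of the flask at 5.1 × 10⁻⁴ mol% does not do so: the flask at 0.005 mol% shows 17.8 % against 19.2 %.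

The earlier runs and the new flask are simulated with constants of no real substance, and the scatter is random.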